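**Retrosynthetic overview** (target numbering: C1 acetoxy carbon, C2=C3 alkene, C4 gem-dimethyl carbon, C5 CHBr, C6 CH2; C1'/C2' side chain)
1. Endgame: acetate from the C1 alcohol; both C–Br bonds by SN2 inversion of the C5 and C1' carbinols, which come from one diketone by a double CBS reduction.
2. Key disconnection: C1–C2 and C3–C4, formed in one operation by a Lewis acid-promoted formal [4+2] union of a 3-alkoxy-2,2-dimethylcyclobutanone (C1, C6, C5, C4) with 1-chlorobut-3-yn-2-one (C2, C3, C1', C2').
3. Enabling feature: the C1 oxygen and C5 are 1,3-related across C6, and C5 is flanked by the quaternary C4. With C5 at the ketone level, C1–C6–C5–C4 is a β-alkoxy ketone that can be stored as a strained push–pull cyclobutanone, a latent 1,4-zwitterion (enolate at C4, oxocarbenium at C1). The C2=C3 alkene with C1' at the ketone level is an ynone of complementary polarity.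
4. Ring order: first the temporary four-membered ring (dimethylketene plus a vinyl ether, [2+2]); then the cyclohexene, the only ring of the target, in the key step at the expense of the cyclobutane.
5. Stereocontrol: C1 from a removable 1-(naphthalen-2-yl)ethyl group on oxygen (both cyclobutanone epimers converge through the planar oxocarbenium); C5 and C1' from one (S)-CBS catalyst followed by two inversions.

Key step: step 4

Remark: the facial bias of the auxiliary in step 4 is expected from an allylic-strain model of the oxocarbenium ion; the two enantiomers of the alcohol are equally available, and step 1 uses the one that delivers the drawn C1 configuration.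

Step 1
Reactants: 1 1-(naphthalen-2-yl)ethan-1-ol (the enantiomer that furnishes (5R)-13); 2 butyl vinyl ether
Product: 3 2-[1-(ethenyloxy)ethyl]naphthalene
Conditions: Pd(OCOCF3)2 (cat.), 4,7-diphenyl-1,10-phenanthroline (cat.), Et3N (cat.), neat 2 (excess), 75 °C
Reagents that add atoms: none
Why: Palladium-catalysed transfer vinylation (transetherification) moves the vinyl group onto the secondary alcohol without touching its stereocentre, the excess vinyl ether driving the equilibrium.

Step 2
Reactants: 3 2-[1-(ethenyloxy)ethyl]naphthalene; 4 2-methylpropanoyl chloride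
Product: 6 2,2-dimethyl-3-[1-(naphthalen-2-yl)ethoxy]cyclobutan-1-one (both epimers at ring C3), via dimethylketene 5 (not isolated)
Conditions: Et3N, MeCN, reflux, slow addition of 4 (excess)
Reagents that add atoms: none
Why: Ketene–enol ether [2+2] cycloaddition joins the ketene carbonyl carbon to the vinyl CH2 and gives the 3-alkoxy-2,2-dimethylcyclobutanone; the new ring stereocentre forms unselectively, which is immaterial because step 4 erases it.

Step 3
Reactants: 7 2-chloro-N-methoxy-N-methylacetamide; 8 ethynylmagnesium bromide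
Product: 10 1-chlorobut-3-yn-2-one, via magnesium hemiaminal chelate 9 (not isolated)
Conditions: THF, −78 to 0 °C; poured into cold 1 M HCl; used as a fresh CH2Cl2 solution
Reagents that add atoms: none
Why: Weinreb ketone synthesis: the chelated tetrahedral adduct prevents over-addition, and the cold acidic quench protonates the released N,O-dimethylhydroxylamine so that it cannot add to the ynone.

Step 4
Reactants: 6 2,2-dimethyl-3-[1-(naphthalen-2-yl)ethoxy]cyclobutan-1-one; 10 1-chlorobut-3-yn-2-one
Product: 13 (5R)-4-(chloroacetyl)-2,2-dimethyl-5-[1-(naphthalen-2-yl)ethoxy]cyclohex-3-en-1-one, via boron enolate oxocarbenium zwitterion 11 (not isolated), via allenolate oxocarbenium zwitterion 12 (not isolated)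
Conditions: BF3·OEt2 (1.2 equiv), CH2Cl2, −78 to −40 °C; then Et3N, aq. NaHCO3
Reagents that add atoms: none
Why: Proposed new method: BF3 opens either epimer of the push–pull cyclobutanone between the gem-dimethyl carbon and the alkoxy carbon to the 1,4-zwitterion 11; its enolate carbon adds in a Mukaiyama–Michael sense to the unsubstituted terminus of the BF3-activated ynone (C3–C4 bond) to give allenolate 12, whose α-carbon then attacks the tethered oxocarbenium (C1–C2 bond). The closest known reaction type is the Lewis acid-promoted formal [4+2] cycloaddition of 3-alkoxycyclobutanones with aldehydes, ketones, silyl enol ethers and allylsilanes, here extended to an electron-poor alkyne, which is needed because the equivalent 1-alkoxy-3-silyloxy diene carries a Z-methyl group that disfavours the s-cis geometry of a concerted cycloaddition. The only ring, the cyclohexene, is closed by a 6-(enolexo)-exo-trig aldol-type addition. The one new stereocentre, C1, is controlled by the 1-(naphthalen-2-yl)ethyl group on the oxocarbenium oxygen: its C–H eclipses the C=O+ bond to minimise allylic 1,3-strain, naphthyl shields one face, and addition is expected on the methyl-flanked face, the enantiomer of the auxiliary being selected to give (R) at C1. The step needs conjugate rather than carbonyl attack on the ynone, secured by the fully substituted enolate carbon meeting an unhindered alkyne CH. It also needs six- rather than four-membered closure, secured by the oxocarbenium being the strongest electrophile in reach and the six-membered ring being strain-free.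

Step 5
Reactants: 13 (5R)-4-(chloroacetyl)-2,2-dimethyl-5-[1-(naphthalen-2-yl)ethoxy]cyclohex-3-en-1-one
Product: 14 (1R,5R)-4-[(1S)-2-chloro-1-hydroxyethyl]-2,2-dimethyl-5-[1-(naphthalen-2-yl)ethoxy]cyclohex-3-en-1-ol
Conditions: (S)-2-methyl-CBS-oxazaborolidine (0.5 equiv), BH3·SMe2 (2.5 equiv), THF, −30 to 0 °C; then MeOH
Reagents that add atoms: none
Why: Corey–Bakshi–Shibata reduction under reagent control: the (S)-catalyst places the larger flank of each ketone (quaternary C4 for the ring ketone, the trisubstituted alkenyl for the chloromethyl ketone) where phenyl sits in acetophenone, which should give the (5R)-carbinol (trans to the C1 ether) and the (1'S)-carbinol by 1,2-reduction.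

Step 6
Reactants: 14 (1R,5R)-4-[(1S)-2-chloro-1-hydroxyethyl]-2,2-dimethyl-5-[1-(naphthalen-2-yl)ethoxy]cyclohex-3-en-1-ol
Product: 15 2-[1-{[(1R,5S)-5-bromo-2-[(1R)-1-bromo-2-chloroethyl]-4,4-dimethylcyclohex-2-en-1-yl]oxy}ethyl]naphthalene
Conditions: CBr4 (6 equiv), PPh3 (5 equiv), toluene, 0 °C then 60 °C
Reagents that add atoms: carbon tetrabromide, BrC(Br)(Br)Br
Why: Double Appel reaction: bromide displaces each phosphorus-activated oxygen by SN2 with inversion, giving (5S) and (1'R); the allylic centre reacts cold (SN2' is blocked by the neopentyl C3, ionisation is disfavoured by the β-chlorine), and the neopentyl ring centre reacts on warming through the conformer with an axial leaving group.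

Step 7
Reactants: 15 2-[1-{[(1R,5S)-5-bromo-2-[(1R)-1-bromo-2-chloroethyl]-4,4-dimethylcyclohex-2-en-1-yl]oxy}ethyl]naphthalene
Product: 16 (1R,5S)-5-bromo-2-[(1R)-1-bromo-2-chloroethyl]-4,4-dimethylcyclohex-2-en-1-ol
Conditions: DDQ (1.5 equiv), CH2Cl2/pH 7 phosphate buffer, 0 °C to rt
Reagents that add atoms: none
Why: Oxidative cleavage of a naphthylmethyl-type ether: DDQ abstracts the naphthylic hydride, water traps the cation and the hemiketal collapses to the free alcohol, leaving the C1–O bond, its configuration and the halides untouched.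

Step 8
Reactants: 16 (1R,5S)-5-bromo-2-[(1R)-1-bromo-2-chloroethyl]-4,4-dimethylcyclohex-2-en-1-ol
Product: 17 (1R,5S)-5-bromo-2-[(1R)-1-bromo-2-chloroethyl]-4,4-dimethylcyclohex-2-en-1-yl acetate
Conditions: Ac2O, pyridine, DMAP (cat.), CH2Cl2, 0 °C
Reagents that add atoms: acetic anhydride, CC(=O)OC(C)=O
Why: DMAP-catalysed acylation of the secondary allylic alcohol proceeds with retention at C1; short cold exposure spares the allylic bromide.

**Compound list**
1 | 1-(naphthalen-2-yl)ethan-1-ol (one enantiomer; the structures do not show the hand of this auxiliary, free or attached) | CC(O)c1ccc2ccccc2c1 | starting material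
2 | butyl vinyl ether | C=COCCCC | starting material
3 | 2-[1-(ethenyloxy)ethyl]naphthalene | CC(OC=C)c1ccc2ccccc2c1 | intermediate
4 | 2-methylpropanoyl chloride (isobutyryl chloride) | CC(C)C(=O)Cl | starting material
5 | dimethylketene (not isolated) | CC(C)=C=O | intermediate
6 | 2,2-dimethyl-3-[1-(naphthalen-2-yl)ethoxy]cyclobutan-1-one (both epimers at ring C3) | CC(OC1CC(=O)C1(C)C)c1ccc2ccccc2c1 | intermediate
7 | 2-chloro-N-methoxy-N-methylacetamide | CON(C)C(=O)CCl | starting material
8 | ethynylmagnesium bromide | C#C[Mg]Br | starting material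
9 | bromomagnesium 1-chloro-2-[methoxy(methyl)amino]but-3-yn-2-olate, the magnesium hemiaminal chelate (not isolated) | CON(C)C(CCl)(C#C)O[Mg]Br | intermediate
10 | 1-chlorobut-3-yn-2-one | C#CC(=O)CCl | intermediate
11 | ring-opened 1,4-zwitterion: trifluoroborate enolate at the gem-dimethyl carbon, O-[1-(naphthalen-2-yl)ethyl] oxocarbenium at the former alkoxy carbon (not isolated) | CC([O+]=CCC(O[B-](F)(F)F)=C(C)C)c1ccc2ccccc2c1 | intermediate
12 | conjugate adduct: trifluoroborate allenolate tethered to the same oxocarbenium (not isolated) | CC([O+]=CCC(=O)C(C)(C)C=C=C(O[B-](F)(F)F)CCl)c1ccc2ccccc2c1 | intermediate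
13 | (5R)-4-(chloroacetyl)-2,2-dimethyl-5-[1-(naphthalen-2-yl)ethoxy]cyclohex-3-en-1-one | CC(O[C@@H]1CC(=O)C(C)(C)C=C1C(=O)CCl)c1ccc2ccccc2c1 | intermediate
14 | (1R,5R)-4-[(1S)-2-chloro-1-hydroxyethyl]-2,2-dimethyl-5-[1-(naphthalen-2-yl)ethoxy]cyclohex-3-en-1-ol | CC(O[C@@H]1C[C@@H](O)C(C)(C)C=C1[C@H](O)CCl)c1ccc2ccccc2c1 | intermediate
15 | 2-[1-{[(1R,5S)-5-bromo-2-[(1R)-1-bromo-2-chloroethyl]-4,4-dimethylcyclohex-2-en-1-yl]oxy}ethyl]naphthalene | CC(O[C@@H]1C[C@H](Br)C(C)(C)C=C1[C@@H](Br)CCl)c1ccc2ccccc2c1 | intermediate
16 | (1R,5S)-5-bromo-2-[(1R)-1-bromo-2-chloroethyl]-4,4-dimethylcyclohex-2-en-1-ol | O[C@@H]1C[C@H](Br)C(C)(C)C=C1[C@@H](Br)CCl | intermediate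
17 | (1R,5S)-5-bromo-2-[(1R)-1-bromo-2-chloroethyl]-4,4-dimethylcyclohex-2-en-1-yl acetate | CC(=O)O[C@@H]1C[C@H](Br)C(C)(C)C=C1[C@@H](Br)CCl | target

**Step count:** 8 steps in total. Longest linear sequence: 7 steps (steps 1, 2, 4, 5, 6, 7, 8); step 3 is a one-step branch.

**Steps most likely to fail, with fallbacks**

Step 4 (Proposed new method). The boron enolate may add to the ynone carbonyl instead of the alkyne terminus, which would close to a dihydropyranone. The product may also lose the auxiliary alcohol by β-elimination under the Lewis acid, or the facial bias at the oxocarbenium may be weak. The fallback uses known chemistry and replaces the transient 1,4-dipole by an isolable diene. It sets out from vinyl ether 3 and acid chloride 4: C-acylation in the presence of pyridine (CH2Cl2, 0 °C to rt; no ketene forms with this weaker base) should give (E)-4-methyl-1-[1-(naphthalen-2-yl)ethoxy]pent-1-en-3-one F1. Soft enolisation (TBSOTf, Et3N, Et2O, 0 °C) should give the 1-alkoxy-3-silyloxy diene tert-butyl(dimethyl){[(4E)-2-methyl-5-[1-(naphthalen-2-yl)ethoxy]penta-2,4-dien-3-yl]oxy}silane F2. Diels–Alder reaction of F2 with ynone 10 (toluene, 80 °C, or ZnCl2 in CH2Cl2, where the addition is expected to run stepwise) should give the cyclohexa-1,4-diene 1-{(6R)-4-[(tert-butyldimethylsilyl)oxy]-3,3-dimethyl-6-[1-(naphthalen-2-yl)ethoxy]cyclohexa-1,4-dien-1-yl}-2-chloroethan-1-one F3. Dilute HCl in THF should hydrolyse F3 to 13, where the fallback comes back to the route. The C1 epimers of 13 are diastereomers and can be separated if the selectivity is low.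

Step 6. The SN2 displacement at the neopentyl C5 carbinol is slow, so on warming E2 elimination or methyl migration can compete. Meanwhile the allylic C1' bromide, formed first, is exposed to bromide and phosphine and may lose configuration or be alkylated. The fallback stages the two substitutions by protection and sets out from diol 14. Selective silylation of the less hindered allylic carbinol (TBSCl, imidazole, DMF, 0 °C) should give (1R,5R)-4-[(1S)-1-{[tert-butyl(dimethyl)silyl]oxy}-2-chloroethyl]-2,2-dimethyl-5-[1-(naphthalen-2-yl)ethoxy]cyclohex-3-en-1-ol F4. The neopentyl carbinol alone is then brominated under forcing Appel conditions (CBr4, PPh3, toluene, 70 °C) to tert-butyl{(1S)-1-[(4S,6R)-4-bromo-3,3-dimethyl-6-[1-(naphthalen-2-yl)ethoxy]cyclohex-1-en-1-yl]-2-chloroethoxy}dimethylsilane F5. HF·pyridine in THF should free (1S)-1-[(4S,6R)-4-bromo-3,3-dimethyl-6-[1-(naphthalen-2-yl)ethoxy]cyclohex-1-en-1-yl]-2-chloroethan-1-ol F6. A cold Appel reaction (CBr4, PPh3, CH2Cl2, −20 °C) then gives 15, where the fallback comes back to the route.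

Step 7. Hydride abstraction by DDQ at the hindered tertiary naphthylic C–H may be slow, or abstraction may occur at the allylic C1–H and over-oxidise the ring. The fallback exchanges the ether for the ester directly, without a free alcohol, and sets out from 15. Acetolysis with Ac2O and catalytic FeCl3 (CH2Cl2, −20 °C) should ionise the secondary naphthylic C–O bond and acetylate the released C1 oxygen with retention. This gives 17 directly, so the fallback comes back at the target and merges steps 7 and 8 (no new compound, F0).

**Further compounds**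
F1 | step 4 | (E)-4-methyl-1-[1-(naphthalen-2-yl)ethoxy]pent-1-en-3-one | CC(O/C=C/C(=O)C(C)C)c1ccc2ccccc2c1
F2 | step 4 | tert-butyl(dimethyl){[(4E)-2-methyl-5-[1-(naphthalen-2-yl)ethoxy]penta-2,4-dien-3-yl]oxy}silane | CC(O/C=C/C(O[Si](C)(C)C(C)(C)C)=C(C)C)c1ccc2ccccc2c1
F3 | step 4 | 1-{(6R)-4-[(tert-butyldimethylsilyl)oxy]-3,3-dimethyl-6-[1-(naphthalen-2-yl)ethoxy]cyclohexa-1,4-dien-1-yl}-2-chloroethan-1-one | CC(O[C@@H]1C=C(O[Si](C)(C)C(C)(C)C)C(C)(C)C=C1C(=O)CCl)c1ccc2ccccc2c1
F4 | step 6 | (1R,5R)-4-[(1S)-1-{[tert-butyl(dimethyl)silyl]oxy}-2-chloroethyl]-2,2-dimethyl-5-[1-(naphthalen-2-yl)ethoxy]cyclohex-3-en-1-ol | CC(O[C@@H]1C[C@@H](O)C(C)(C)C=C1[C@H](O[Si](C)(C)C(C)(C)C)CCl)c1ccc2ccccc2c1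
F5 | step 6 | tert-butyl{(1S)-1-[(4S,6R)-4-bromo-3,3-dimethyl-6-[1-(naphthalen-2-yl)ethoxy]cyclohex-1-en-1-yl]-2-chloroethoxy}dimethylsilane | CC(O[C@@H]1C[C@H](Br)C(C)(C)C=C1[C@H](O[Si](C)(C)C(C)(C)C)CCl)c1ccc2ccccc2c1
F6 | step 6 | (1S)-1-[(4S,6R)-4-bromo-3,3-dimethyl-6-[1-(naphthalen-2-yl)ethoxy]cyclohex-1-en-1-yl]-2-chloroethan-1-ol | CC(O[C@@H]1C[C@H](Br)C(C)(C)C=C1[C@H](O)CCl)c1ccc2ccccc2c1
F0 | step 7 | none | none
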